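## The problem

Compound 28 is a labdane-type diterpenoid (labdane numbering: C4 CMe2, C5 ring-fusion CH, C6 C=O, C7 CHOH, C8 C(OAc)CH3, C9 spiro carbon, C10 angular CCH3, C11–C12 CH2CH2, C13 second spiro carbon, C14=C15 enol ether, C16 OCH2). Its decalin (rings A and B) is cis-fused, with H-5 and the C10 methyl on the same face. C9 is spiro-linked through a tetrahydrofuran (ring C, oxygen between C9 and C13) to a 2,3-dihydrofuran (ring D) that is itself spiro at C13. Ring B is oxidised on four adjacent carbons: the C6 ketone, the C7 secondary alcohol, the C8 tertiary acetate and the C9 tertiary ether. C8 and C9 lie next to the quaternary C10, so every bond to C9 has to be made in a crowded environment.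

There are six stereocentres (5R,7R,8R,9S,10S,13S). C10 can be bought and can control C8. The C8 oxygen is cis to the C9 oxygen and homoallylic to a 5,6-alkene, so it can direct reagents to the α face at C9 and at C5/C6. The C8 substituents flank C7. C13 is separated from the decalin by two methylene groups and needs reagent control.

Several groups are fragile:
- The enol ether next to the spiro ether carbon would aromatise to a furan with acid, opening ring C.
- The β-acetoxy ketone would eliminate with base.
- The tertiary acetate beside a free secondary alcohol cannot be made by selective acylation.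
- H-5 is α to the ketone, so the cis fusion must be set kinetically and not equilibrated.

The feature that opens the structure is the C8 tertiary carbinol carbon with its methyl group, bonded directly to C9. With C9 at the ketone level this is a 2-hydroxy-2-methylcyclohexanone, the signature product of an acyloin shift in a 1-acetylcyclopentanol. Ring B (C5–C10) can therefore be grown from a hydrindene carrying hydroxyl and acetyl on C9, with C7–C8 formed in the shift.

## Retrosynthesis

**Ring D (O–C15).** The enol ether is disconnected last, giving the homopropargylic alcohol 27 (C14≡C15 terminal alkyne, C16 as CH2OH on C13). Lactol dehydration or lactone reduction would expose the ketone, the acetate and the free 7-hydroxyl to hydride or sulfonylating reagents. An alkynol cycloisomerisation is a neutral isomerisation and can be the final step. It must close only in the endo sense onto the terminal alkyne carbon.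

**C7–O.** Compound 27 comes from the silyl ether 26, and 26 from the silyl enol ether 23 of ketone 22. The hydroxyl is introduced after the acetate, because a secondary alcohol could not stay free while the hindered tertiary one is acylated. A metal enolate is excluded by the β-acetate, so the neutral silyl enol ether is oxidised. The forward step needs enolisation toward C7 and β-face attack.

**C6=O and H-5.** Ketone 22 is traced to the 5α,6α-epoxide 21 through a 1,2-hydride shift, which delivers H-5 on the face opposite the epoxide oxygen. Hydroboration would add H and O to the same face and gives no such link between oxygen delivery and the ring fusion. Epoxide 21 is the acetate of 20, and 20 comes from alkene 19 by delivery of oxygen from the homoallylic 8α-hydroxyl. The order is therefore epoxidation, then acetylation, then rearrangement.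

**C14–C15.** Alkyne 19 is cut back by one carbon to aldehyde 18 and the primary alcohol 17. C13 then carries two chemically different CH2O arms.

**Ring C (O9–C13) and the C13 configuration.** Both carbons of this ether bond are tertiary, so only an epoxide can serve as the electrophile with stereocontrol. Compound 17 arises from oxirane 16 by 5-exo opening with inversion. Oxirane 16 is the silyl ether of 15, the Sharpless epoxide of the 2-substituted allylic alcohol 14. An oxa-Michael or halo-etherification closure would leave C13 to substrate control across two methylenes. Silylation before ring opening keeps the two arms distinct.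

**C11–C12.** Triol 14 is cut into the spiro-oxirane 12 (electrophilic C11, C9–O already in place) and 2-methylprop-2-en-1-ol 13, used as its dianion. This supplies C12, C13, C14 and C16 in one bond formation.

**C9–O and C9=C11.** A side-chain nucleophile added to the C9 ketone of 10 would be expected to enter from the α face, away from the two β methyl groups, and give the wrong C9 epimer. The polarity is therefore inverted. Ketone 10 is methylenated to 11, and the 8α-hydroxyl delivers oxygen to the α face to give 12.

**Key disconnection (C7–C8).** Ketol 10 is the ring-enlarged isomer of the acetyl carbinol 9. The shift of C7 from C9 to the acetyl carbon forms ring B, the C9 ketone and the C8 stereocentre together. Because 9 has its hydroxyl cis to the angular methyl, the required C8 configuration follows from an open (base) transition state; a chelating Lewis acid would give the epimer.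

**C8–C9.** Compound 9 comes from the hexahydroindenone 6 and ethyl vinyl ether 7 as an acetyl anion equivalent, added anti to the angular methyl.

**Hydrindenone.** Compound 6 is reached from the (S)-Hajos–Parrish ketone 1 by the sequence established in the Wieland–Miescher series: ketal 2, deconjugative gem-dimethylation to 3, Wolff–Kishner reduction to 5 and deketalisation.

## Roads not taken

Alternative 1: The cut is C5–C10 in ring A, with C2–O as the bond given up. An Ireland–Claisen rearrangement of the silyl ketene acetal of an alkenyl-substituted six-membered lactone (LiN(i-Pr)2, Me3SiCl, then heat) would give the cyclohexene acid A1. In A1 the acid carbon (C6) on C5 and the silyloxymethyl carbon (C9) on the quaternary C10 are cis.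
- Merit: the boat transition state enforced by the lactone fixes the C5/C10 relationship, the ring fusion of 28, in one pericyclic step at the outset. In this respect it is better than the late epoxide rearrangement used here.
- Weak points: A1 contains none of ring B. C6–C7, C7–C8 and C8–C9 would all still have to be made, and C9 arrives as a primary CH2O carbon that must become a fully substituted spiro carbinol carbon. The C1–C2 alkene must be removed, and C5 stays α to a carboxyl (later a ketone) throughout. The enantiopure lactone needs its own synthesis with a defined carbinol centre and alkene geometry.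
- Comparison: against the better fusion control, the chosen plan delivers ring B complete with the C8 hydroxyl/methyl pair and the C9 carbonyl in one rearrangement from a commercial enantiopure dione.

Alternative 2: The cut is C13–C14. A diazoacetate ester on the C16 oxygen of a 9,13-epoxy precursor with a tertiary C13–H would lose N2 with Rh2(OAc)4 or Rh2(cap)4. The carbenoid would insert into C13–H with retention and close ring D as the γ-lactone A2 (8-hydroxyl as methoxymethyl ether).
- Merits: C–H bonds α to an ether oxygen are activated for insertion, five-membered closure is the normal mode, and the quaternary C13 is formed without an ionisable intermediate. Ring D arrives in one step from an alcohol, which is shorter than the five operations (steps 10–14) spent here on C13 and the alkyne.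
- Weak points: the stereochemical problem is only moved, since the C13–H centre must first be set relative to C9 under substrate control. The carbenoid can also cyclopropanate the 5,6-alkene of A2 or insert next to the other ether carbon. The lactone must later be reduced and dehydrated to the enol ether, which the C6 ketone, the C8 acetate and a free C7 hydroxyl do not tolerate. It also offers nothing for ring B.
- Comparison: the chosen plan is longer at ring D, but it fixes C13 by reagent control and closes ring D last by a neutral isomerisation.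

Alternative 3: The cut is C4–C5 and C1–C10. A Diels–Alder reaction of the quinone A3 with the diene A4 under a chiral oxazaborolidinium Lewis acid would give the cis-fused enedione A5. A5 carries the angular methyl, the gem-dimethyl group, both ring-B carbonyls and the C8 methyl.
- Merit: this is by far the shortest entry to a cis-decalin of the right constitution, one catalytic asymmetric step against six steps to 10. On step count to the bicyclic core it is clearly superior.
- Weak points: A4 has two substituents on one diene terminus and reaches the s-cis conformation poorly. That terminus must bond to C5 while the methyl-bearing quinone carbon becomes C10, so rate, regiochemistry and enantioselectivity are all uncertain. In A5 the C5 centre is α to a carbonyl from the first step, C6 and C9 must be told apart, the 2,3-alkene must be removed, and the C7=C8 enedione must become a trans hydroxyl/tertiary acetate pair, which cis-dihydroxylation does not give.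
- Comparison: against this brevity the chosen plan sets an unambiguous absolute configuration from the chiral pool, a single carbonyl at C9, and a C8 carbinol formed with the right configuration in the key step.

Key step: step 6

Remark on the chemistry: the given descriptors are read as a cis A/B fusion (H-5 and the C10 methyl both β), 7β-OH, 8α-OAc/8β-CH3 and the C9 ether oxygen α; the route is built for exactly this isomer.

## Route

Step 1
Reactants: 1 (S)-Hajos–Parrish ketone [(7aS)-7a-methyl-2,3,7,7a-tetrahydro-1H-indene-1,5(6H)-dione]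
Product: 2 (7aS)-7a-methyl-2,3,7,7a-tetrahydrospiro[indene-1,2'-[1,3]dioxolan]-5(6H)-one
Conditions: 2-ethyl-2-methyl-1,3-dioxolane, ethylene glycol (cat.), p-TsOH·H2O (cat.), rt
Reagents that add atoms: 2-ethyl-2-methyl-1,3-dioxolane, CCC1(C)OCCO1
Why: Acid-catalysed transketalisation is selective for the saturated cyclopentanone carbonyl, because the conjugated enone carbonyl is much less electrophilic. This is the usual differentiation of such bicyclic enediones and leaves C7a untouched.

Step 2
Reactants: 2 (7aS)-7a-methyl-2,3,7,7a-tetrahydrospiro[indene-1,2'-[1,3]dioxolan]-5(6H)-one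
Product: 3 (7aS)-4,4,7a-trimethyl-2,4,7,7a-tetrahydrospiro[indene-1,2'-[1,3]dioxolan]-5(6H)-one
Conditions: KOt-Bu (3 equiv), MeI (6 equiv), t-BuOH–THF, 0 °C to rt
Reagents that add atoms: iodomethane, CI
Why: Deconjugative α,α-dialkylation through the extended enolate: both methyl groups enter at C4 and the double bond moves to C3=C3a, as in the Wieland–Miescher series. No stereocentre is formed.

Step 3
Reactants: 3 (7aS)-4,4,7a-trimethyl-2,4,7,7a-tetrahydrospiro[indene-1,2'-[1,3]dioxolan]-5(6H)-one
Product: 5 (7aS)-4,4,7a-trimethyl-2,4,5,6,7,7a-hexahydrospiro[indene-1,2'-[1,3]dioxolane], via hydrazone 4 (not isolated)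
Conditions: N2H4·H2O, KOH, diethylene glycol, 130 °C then 200 °C
Reagents that add atoms: none
Why: Wolff–Kishner reduction removes the hindered, non-conjugated C5 carbonyl. The ketal and the isolated trisubstituted alkene should survive hot alkali.

Step 4
Reactants: 5 (7aS)-4,4,7a-trimethyl-2,4,5,6,7,7a-hexahydrospiro[indene-1,2'-[1,3]dioxolane]
Product: 6 (7aS)-4,4,7a-trimethyl-2,4,5,6,7,7a-hexahydro-1H-inden-1-one
Conditions: PPTS, THF–H2O (4:1), 50 °C
Reagents that add atoms: water, O
Why: Mild acid hydrolysis of the dioxolane. A weak acid is chosen so that the β,γ double bond does not move into conjugation.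

Step 5
Reactants: 6 (7aS)-4,4,7a-trimethyl-2,4,5,6,7,7a-hexahydro-1H-inden-1-one; 7 ethyl vinyl ether
Product: 9 1-[(1S,7aS)-1-hydroxy-4,4,7a-trimethyl-2,4,5,6,7,7a-hexahydro-1H-inden-1-yl]ethan-1-one, via ethoxyvinyl carbinol 8 (not isolated)
Conditions: 7, t-BuLi, THF, −78 to 0 °C; CeCl3, −78 °C; then 6, −78 °C; then 1 M aq. HCl, THF, 0 °C
Reagents that add atoms: water, O
Why: 1,2-Addition of a 1-ethoxyvinyl metal (acetyl anion equivalent), with cerium suppressing enolisation of the doubly activated C2–H. Attack anti to the angular methyl should place the hydroxyl cis to that methyl (1S). Enol ether hydrolysis then frees the methyl ketone.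

Step 6
Reactants: 9 1-[(1S,7aS)-1-hydroxy-4,4,7a-trimethyl-2,4,5,6,7,7a-hexahydro-1H-inden-1-yl]ethan-1-one
Product: 10 (2R,8aS)-2-hydroxy-2,5,5,8a-tetramethyl-3,5,6,7,8,8a-hexahydronaphthalen-1(2H)-one
Conditions: KOH (2 equiv), MeOH–H2O (10:1), 60 °C
Reagents that add atoms: none
Why: Base-mediated α-ketol (acyloin) rearrangement: the C9 alkoxide pushes the C9–C7 σ bond onto the acetyl carbon C8 in a suprafacial 1,2-shift, so C9 becomes the ketone and the former carbonyl oxygen the C8 hydroxyl. The closest known reaction is the alkali-promoted D-homoannulation of 17-hydroxy-20-oxo steroids, in which the ring methylene migrates. Ring B is closed by one-carbon ring enlargement (C8 inserted between C7 and C9, cyclopentene to cyclohexene), not by an end-to-end cyclisation, and relief of strain in the five-membered carbinol drives it. The only new stereocentre, C8, is set by the C9 configuration of 9 together with the open transition state expected for a potassium alkoxide in methanol: the two oxygens lie anti, C7 bonds to the carbonyl face turned toward it, and the new methyl ends cis to the C10 methyl (8R). A chelating Lewis acid such as BF3·OEt2 or Al(Oi-Pr)3 would hold the oxygens syn and give the C8 epimer from 9, so it is avoided. The step needs migration of C7 rather than C10; C7 is an unhindered allylic methylene whose shift joins C8 to a CH2, whereas migration of C10 would have to join two fully substituted carbons. C10 and the 5,6-alkene are spectators, and 10 has no enolisable position next to C9.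

Step 7
Reactants: 10 (2R,8aS)-2-hydroxy-2,5,5,8a-tetramethyl-3,5,6,7,8,8a-hexahydronaphthalen-1(2H)-one
Product: 11 (2R,8aS)-2,5,5,8a-tetramethyl-1-methylidene-1,2,3,5,6,7,8,8a-octahydronaphthalen-2-ol
Conditions: Cp2Ti(μ-Cl)(μ-CH2)AlMe2 (Tebbe reagent, 3 equiv), pyridine (cat.), THF–toluene, −40 °C to rt
Reagents that add atoms: Tebbe reagent, C[Al-]1(C)C[Ti](C2C=CC=C2)(C2C=CC=C2)[Cl+]1
Why: Titanium methylidene olefination; the small Cp2Ti=CH2 unit methylenates carbonyls flanked by fully substituted carbons where phosphorus ylides are sluggish. Excess reagent allows for metallation of the free tertiary hydroxyl. No stereocentre is formed.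

Step 8
Reactants: 11 (2R,8aS)-2,5,5,8a-tetramethyl-1-methylidene-1,2,3,5,6,7,8,8a-octahydronaphthalen-2-ol
Product: 12 (1R,2R,8aS)-2,5,5,8a-tetramethyl-3,5,6,7,8,8a-hexahydro-2H-spiro[naphthalene-1,2'-oxiran]-2-ol
Conditions: VO(acac)2 (5 mol %), t-BuOOH (1.1 equiv), CH2Cl2, 0 °C
Reagents that add atoms: tert-butyl hydroperoxide, CC(C)(C)OO
Why: Hydroxyl-directed epoxidation of an allylic alcohol: the C8 vanadate ester delivers oxygen to the alkene face syn to the 8α-hydroxyl, which is also the face away from the C8 and C10 methyl groups. The oxirane oxygen is therefore α and C11 β, the C9 configuration of 28. The homoallylic 5,6-alkene should react much more slowly.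

Step 9
Reactants: 12 (1R,2R,8aS)-2,5,5,8a-tetramethyl-3,5,6,7,8,8a-hexahydro-2H-spiro[naphthalene-1,2'-oxiran]-2-ol; 13 2-methylprop-2-en-1-ol
Product: 14 (1S,2R,8aS)-1-[3-(hydroxymethyl)but-3-en-1-yl]-2,5,5,8a-tetramethyl-1,2,3,5,6,7,8,8a-octahydronaphthalene-1,2-diol
Conditions: 13 (4 equiv), n-BuLi (8 equiv), TMEDA, Et2O–hexane, 0 °C to rt; then 12, THF, −20 °C to rt; then H2O
Reagents that add atoms: none
Why: SN2 epoxide opening at the unsubstituted oxirane carbon C11 by an allyllithium-type carbon nucleophile (the dianion of 13). C9 is not touched, and the 8-oxygen is cis to the oxirane oxygen, so it cannot displace it. No new stereocentre.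

Step 10
Reactants: 14 (1S,2R,8aS)-1-[3-(hydroxymethyl)but-3-en-1-yl]-2,5,5,8a-tetramethyl-1,2,3,5,6,7,8,8a-octahydronaphthalene-1,2-diol
Product: 15 (1S,2R,8aS)-1-{2-[(2S)-2-(hydroxymethyl)oxiran-2-yl]ethyl}-2,5,5,8a-tetramethyl-1,2,3,5,6,7,8,8a-octahydronaphthalene-1,2-diol
Conditions: Ti(Oi-Pr)4 (1.0 equiv), L-(+)-diethyl tartrate (1.2 equiv), t-BuOOH, 4 Å MS, CH2Cl2, −20 °C
Reagents that add atoms: tert-butyl hydroperoxide, CC(C)(C)OO
Why: Sharpless asymmetric epoxidation of a 2-substituted allylic alcohol. The L-(+)-tartrate catalyst selects the alkene face independently of the remote decalin centres, in the sense that converts 13 into (S)-2-methylglycidol, and should give the (2S)-oxirane. The tertiary hydroxyls and the 5,6-alkene are not substrates.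

Step 11
Reactants: 15 (1S,2R,8aS)-1-{2-[(2S)-2-(hydroxymethyl)oxiran-2-yl]ethyl}-2,5,5,8a-tetramethyl-1,2,3,5,6,7,8,8a-octahydronaphthalene-1,2-diol
Product: 16 (1S,2R,8aS)-1-{2-[(2R)-2-({[tert-butyl(diphenyl)silyl]oxy}methyl)oxiran-2-yl]ethyl}-2,5,5,8a-tetramethyl-1,2,3,5,6,7,8,8a-octahydronaphthalene-1,2-diol
Conditions: TBDPSCl, imidazole, CH2Cl2, 0 °C
Reagents that add atoms: tert-butyl(chloro)diphenylsilane, CC(C)(C)[Si](Cl)(c1ccccc1)c1ccccc1
Why: Selective silylation of the primary alcohol. It distinguishes the two CH2O arms on C13 before the oxirane is opened and so keeps the stereochemical information of step 10 (the descriptor becomes R without a change of geometry).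

Step 12
Reactants: 16 (1S,2R,8aS)-1-{2-[(2R)-2-({[tert-butyl(diphenyl)silyl]oxy}methyl)oxiran-2-yl]ethyl}-2,5,5,8a-tetramethyl-1,2,3,5,6,7,8,8a-octahydronaphthalene-1,2-diol
Product: 17 (8R,9S,10S,13S)-16-[tert-butyl(diphenyl)silyl]oxy-9,13-epoxy-15-norlabd-5-ene-8,14-diol
Conditions: CSA (10 mol %), CH2Cl2, 0 °C
Reagents that add atoms: none
Why: Acid-catalysed 5-exo-tet epoxide opening by the 9-hydroxyl at the tertiary oxirane carbon, with inversion, closes ring C and sets C13 (S). Attack by the 8-hydroxyl would need a six-membered transition state and should be slower.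

Step 13
Reactants: 17 (8R,9S,10S,13S)-16-[tert-butyl(diphenyl)silyl]oxy-9,13-epoxy-15-norlabd-5-ene-8,14-diol
Product: 18 (8R,9S,10S,13R)-16-[tert-butyl(diphenyl)silyl]oxy-8-hydroxy-9,13-epoxy-15-norlabd-5-en-14-al
Conditions: Dess–Martin periodinane, CH2Cl2, 0 °C to rt
Reagents that add atoms: none
Why: Dess–Martin oxidation of the primary alcohol to the aldehyde. The α-carbon is quaternary, so it cannot epimerise, and the tertiary 8-hydroxyl is inert.

Step 14
Reactants: 18 (8R,9S,10S,13R)-16-[tert-butyl(diphenyl)silyl]oxy-8-hydroxy-9,13-epoxy-15-norlabd-5-en-14-al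
Product: 19 (8R,9S,10S,13S)-16-[tert-butyl(diphenyl)silyl]oxy-9,13-epoxylabd-5-en-14-yn-8-ol
Conditions: dimethyl (1-diazo-2-oxopropyl)phosphonate, K2CO3, MeOH, 0 °C to rt
Reagents that add atoms: dimethyl (1-diazo-2-oxopropyl)phosphonate, COP(=O)(OC)C(=[N+]=[N-])C(C)=O
Why: Seyferth–Gilbert homologation with the Ohira–Bestmann reagent converts the non-enolisable aldehyde into the terminal alkyne (C14≡C15) by 1,2-hydride shift in the alkylidene carbene. C13 is not involved.

Step 15
Reactants: 19 (8R,9S,10S,13S)-16-[tert-butyl(diphenyl)silyl]oxy-9,13-epoxylabd-5-en-14-yn-8-ol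
Product: 20 (5R,6S,8R,9S,10S,13S)-16-[tert-butyl(diphenyl)silyl]oxy-5,6:9,13-diepoxylabd-14-yn-8-ol
Conditions: VO(acac)2 (10 mol %), t-BuOOH, toluene, 40 °C
Reagents that add atoms: tert-butyl hydroperoxide, CC(C)(C)OO
Why: Hydroxyl-directed epoxidation of a cyclic homoallylic alcohol (cyclohex-3-en-1-ol type). Oxygen is delivered syn to the axial 8α-hydroxyl and should give the 5α,6α-epoxide needed for the cis fusion. The alkyne is inert.

Step 16
Reactants: 20 (5R,6S,8R,9S,10S,13S)-16-[tert-butyl(diphenyl)silyl]oxy-5,6:9,13-diepoxylabd-14-yn-8-ol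
Product: 21 (5R,6S,8R,9S,10S,13S)-16-[tert-butyl(diphenyl)silyl]oxy-5,6:9,13-diepoxylabd-14-yn-8-yl acetate
Conditions: Ac2O, DMAP (1 equiv), Et3N, CH2Cl2, 40 °C
Reagents that add atoms: acetic anhydride, CC(=O)OC(C)=O
Why: DMAP-catalysed acylation of the only free, tertiary hydroxyl. It is done before the ketone exists, so that no β-acetoxy ketone meets amine base.

Step 17
Reactants: 21 (5R,6S,8R,9S,10S,13S)-16-[tert-butyl(diphenyl)silyl]oxy-5,6:9,13-diepoxylabd-14-yn-8-yl acetate
Product: 22 (5R,8R,9S,10S,13S)-16-[tert-butyl(diphenyl)silyl]oxy-6-oxo-9,13-epoxylabd-14-yn-8-yl acetate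
Conditions: BF3·OEt2 (1.2 equiv), toluene, −78 to −40 °C; Et3N quench
Reagents that add atoms: none
Why: Meinwald rearrangement: Lewis-acid opening at the tertiary C5 with 1,2-shift of the 6β-hydrogen to the β face of C5, anti to the departing α oxygen, should give the C6 ketone with H-5 cis to the C10 methyl. The analogy is the conversion of steroidal 5α,6α-epoxides into 5β-6-ketones. The 8α-acetate is syn to the epoxide and cannot participate.

Step 18
Reactants: 22 (5R,8R,9S,10S,13S)-16-[tert-butyl(diphenyl)silyl]oxy-6-oxo-9,13-epoxylabd-14-yn-8-yl acetate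
Product: 23 (5R,8R,9S,10S,13S)-16-[tert-butyl(diphenyl)silyl]oxy-6-(trimethylsilyloxy)-9,13-epoxylabd-6-en-14-yn-8-yl acetate
Conditions: TMSOTf, Et3N, CH2Cl2, −78 to 0 °C
Reagents that add atoms: trimethylsilyl trifluoromethanesulfonate, C[Si](C)(C)OS(=O)(=O)C(F)(F)F
Why: Soft enolisation and silylation should give the less substituted 6-ene silyl enol ether, because C5–H is shielded by two quaternary neighbours. No free enolate is formed, so the β-acetate is not eliminated and C5 is not epimerised.

Step 19
Reactants: 23 (5R,8R,9S,10S,13S)-16-[tert-butyl(diphenyl)silyl]oxy-6-(trimethylsilyloxy)-9,13-epoxylabd-6-en-14-yn-8-yl acetate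
Product: 26 (5R,7R,8R,9S,10S,13S)-16-[tert-butyl(diphenyl)silyl]oxy-7-hydroxy-6-oxo-9,13-epoxylabd-14-yn-8-yl acetate, via silyloxy epoxide 24 (not isolated), via 7-silyloxy ketone 25 (not isolated)
Conditions: dimethyldioxirane, acetone–CH2Cl2, −78 to 0 °C; then citric acid, MeOH, 0 °C
Reagents that add atoms: dimethyldioxirane, CC1(C)OO1
Why: Rubottom oxidation. The dioxirane should attack C7 from the β face, anti to the axial 8α-acetate on the neighbouring carbon and in the axial sense, and the silyloxy oxirane rearranges by silyl shift to the α-silyloxy ketone, which methanolic citric acid desilylates. This sets C7 (R), trans to the C8 acetate.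

Step 20
Reactants: 26 (5R,7R,8R,9S,10S,13S)-16-[tert-butyl(diphenyl)silyl]oxy-7-hydroxy-6-oxo-9,13-epoxylabd-14-yn-8-yl acetate
Product: 27 (5R,7R,8R,9S,10S,13S)-7,16-dihydroxy-6-oxo-9,13-epoxylabd-14-yn-8-yl acetate
Conditions: HF·pyridine, pyridine, THF, 0 °C to rt
Reagents that add atoms: none
Why: Fluoride cleavage of the silyl ether with buffered HF·pyridine, which should neither eliminate the β-acetate nor disturb the α-ketol. It is done before the acid-labile enol ether exists.

Step 21
Reactants: 27 (5R,7R,8R,9S,10S,13S)-7,16-dihydroxy-6-oxo-9,13-epoxylabd-14-yn-8-yl acetate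
Product: 28 (5R,7R,8R,9S,10S,13S)-7-hydroxy-6-oxo-9,13:15,16-diepoxylabd-14-en-8-yl acetate (CNP0275274.1)
Conditions: Mo(CO)6 (30 mol %), Et3N–Et2O (1:10), hν (350 nm), rt
Reagents that add atoms: none
Why: Molybdenum-carbonyl-catalysed cycloisomerisation of a homopropargylic alcohol: the terminal alkyne becomes a molybdenum vinylidene whose α-carbon (C15) is attacked by the C16 hydroxyl, a 5-endo closure that gives the 2,3-dihydrofuran under non-acidic conditions. C13 is quaternary, so only the 14,15-enol ether can form.

## Compound list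

1 | (S)-Hajos–Parrish ketone, (7aS)-7a-methyl-2,3,7,7a-tetrahydro-1H-indene-1,5(6H)-dione | C[C@]12CCC(=O)C=C1CCC2=O | starting material
2 | (7aS)-7a-methyl-2,3,7,7a-tetrahydrospiro[indene-1,2'-[1,3]dioxolan]-5(6H)-one | C[C@]12CCC(=O)C=C1CCC23OCCO3 | intermediate
3 | (7aS)-4,4,7a-trimethyl-2,4,7,7a-tetrahydrospiro[indene-1,2'-[1,3]dioxolan]-5(6H)-one | C[C@]12CCC(=O)C(C)(C)C1=CCC23OCCO3 | intermediate
4 | hydrazone of 3 at C5 | C[C@]12CCC(=NN)C(C)(C)C1=CCC23OCCO3 | intermediate (not isolated)
5 | (7aS)-4,4,7a-trimethyl-2,4,5,6,7,7a-hexahydrospiro[indene-1,2'-[1,3]dioxolane] | C[C@]12CCCC(C)(C)C1=CCC23OCCO3 | intermediate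
6 | (7aS)-4,4,7a-trimethyl-2,4,5,6,7,7a-hexahydro-1H-inden-1-one | C[C@]12CCCC(C)(C)C1=CCC2=O | intermediate
7 | ethyl vinyl ether | C=COCC | starting material
8 | (1S,7aS)-1-(1-ethoxyethenyl)-4,4,7a-trimethyl-2,4,5,6,7,7a-hexahydro-1H-inden-1-ol | C=C(OCC)[C@]1(O)CC=C2C(C)(C)CCC[C@]12C | intermediate (not isolated)
9 | 1-[(1S,7aS)-1-hydroxy-4,4,7a-trimethyl-2,4,5,6,7,7a-hexahydro-1H-inden-1-yl]ethan-1-one (OH cis to the angular methyl) | CC(=O)[C@]1(O)CC=C2C(C)(C)CCC[C@]12C | intermediate
10 | (2R,8aS)-2-hydroxy-2,5,5,8a-tetramethyl-3,5,6,7,8,8a-hexahydronaphthalen-1(2H)-one | O[C@]1(C)CC=C2C(C)(C)CCC[C@]2(C)C1=O | intermediate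
11 | (2R,8aS)-2,5,5,8a-tetramethyl-1-methylidene-1,2,3,5,6,7,8,8a-octahydronaphthalen-2-ol | O[C@]1(C)CC=C2C(C)(C)CCC[C@]2(C)C1=C | intermediate
12 | (1R,2R,8aS)-2,5,5,8a-tetramethyl-3,5,6,7,8,8a-hexahydro-2H-spiro[naphthalene-1,2'-oxiran]-2-ol (oxirane O cis to OH) | O[C@]1(C)CC=C2C(C)(C)CCC[C@]2(C)[C@@]12CO2 | intermediate
13 | 2-methylprop-2-en-1-ol | CC(=C)CO | starting material
14 | (1S,2R,8aS)-1-[3-(hydroxymethyl)but-3-en-1-yl]-2,5,5,8a-tetramethyl-1,2,3,5,6,7,8,8a-octahydronaphthalene-1,2-diol | O[C@]1(C)CC=C2C(C)(C)CCC[C@]2(C)[C@@]1(O)CCC(=C)CO | intermediate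
15 | (1S,2R,8aS)-1-{2-[(2S)-2-(hydroxymethyl)oxiran-2-yl]ethyl}-2,5,5,8a-tetramethyl-1,2,3,5,6,7,8,8a-octahydronaphthalene-1,2-diol | O[C@]1(C)CC=C2C(C)(C)CCC[C@]2(C)[C@@]1(O)CC[C@]1(CO)CO1 | intermediate
16 | (1S,2R,8aS)-1-{2-[(2R)-2-({[tert-butyl(diphenyl)silyl]oxy}methyl)oxiran-2-yl]ethyl}-2,5,5,8a-tetramethyl-1,2,3,5,6,7,8,8a-octahydronaphthalene-1,2-diol | O[C@]1(C)CC=C2C(C)(C)CCC[C@]2(C)[C@@]1(O)CC[C@]1(CO[Si](c2ccccc2)(c2ccccc2)C(C)(C)C)CO1 | intermediate
17 | (8R,9S,10S,13S)-16-[tert-butyl(diphenyl)silyl]oxy-9,13-epoxy-15-norlabd-5-ene-8,14-diol | O[C@]1(C)CC=C2C(C)(C)CCC[C@]2(C)[C@@]12CC[C@@](CO[Si](c3ccccc3)(c3ccccc3)C(C)(C)C)(CO)O2 | intermediate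
18 | (8R,9S,10S,13R)-16-[tert-butyl(diphenyl)silyl]oxy-8-hydroxy-9,13-epoxy-15-norlabd-5-en-14-al | O[C@]1(C)CC=C2C(C)(C)CCC[C@]2(C)[C@@]12CC[C@@](CO[Si](c3ccccc3)(c3ccccc3)C(C)(C)C)(C=O)O2 | intermediate
19 | (8R,9S,10S,13S)-16-[tert-butyl(diphenyl)silyl]oxy-9,13-epoxylabd-5-en-14-yn-8-ol | O[C@]1(C)CC=C2C(C)(C)CCC[C@]2(C)[C@@]12CC[C@@](CO[Si](c3ccccc3)(c3ccccc3)C(C)(C)C)(C#C)O2 | intermediate
20 | (5R,6S,8R,9S,10S,13S)-16-[tert-butyl(diphenyl)silyl]oxy-5,6:9,13-diepoxylabd-14-yn-8-ol (5α,6α-epoxide) | O[C@]1(C)C[C@@H]2O[C@@]23C(C)(C)CCC[C@]3(C)[C@@]14CC[C@@](CO[Si](c5ccccc5)(c5ccccc5)C(C)(C)C)(C#C)O4 | intermediate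
21 | (5R,6S,8R,9S,10S,13S)-16-[tert-butyl(diphenyl)silyl]oxy-5,6:9,13-diepoxylabd-14-yn-8-yl acetate | CC(=O)O[C@]1(C)C[C@@H]2O[C@@]23C(C)(C)CCC[C@]3(C)[C@@]14CC[C@@](CO[Si](c5ccccc5)(c5ccccc5)C(C)(C)C)(C#C)O4 | intermediate
22 | (5R,8R,9S,10S,13S)-16-[tert-butyl(diphenyl)silyl]oxy-6-oxo-9,13-epoxylabd-14-yn-8-yl acetate (cis-fused) | CC(=O)O[C@]1(C)CC(=O)[C@@H]2C(C)(C)CCC[C@]2(C)[C@@]12CC[C@@](CO[Si](c3ccccc3)(c3ccccc3)C(C)(C)C)(C#C)O2 | intermediate
23 | (5R,8R,9S,10S,13S)-16-[tert-butyl(diphenyl)silyl]oxy-6-(trimethylsilyloxy)-9,13-epoxylabd-6-en-14-yn-8-yl acetate | CC(=O)O[C@]1(C)C=C(O[Si](C)(C)C)[C@@H]2C(C)(C)CCC[C@]2(C)[C@@]12CC[C@@](CO[Si](c3ccccc3)(c3ccccc3)C(C)(C)C)(C#C)O2 | intermediate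
24 | (5R,6R,7R,8R,9S,10S,13S)-16-[tert-butyl(diphenyl)silyl]oxy-6-(trimethylsilyloxy)-6,7:9,13-diepoxylabd-14-yn-8-yl acetate (6β,7β-epoxide) | CC(=O)O[C@]1(C)[C@H]3O[C@@]3(O[Si](C)(C)C)[C@@H]2C(C)(C)CCC[C@]2(C)[C@@]12CC[C@@](CO[Si](c4ccccc4)(c4ccccc4)C(C)(C)C)(C#C)O2 | intermediate (not isolated)
25 | (5R,7R,8R,9S,10S,13S)-16-[tert-butyl(diphenyl)silyl]oxy-6-oxo-7-(trimethylsilyloxy)-9,13-epoxylabd-14-yn-8-yl acetate | CC(=O)O[C@]1(C)[C@@H](O[Si](C)(C)C)C(=O)[C@@H]2C(C)(C)CCC[C@]2(C)[C@@]12CC[C@@](CO[Si](c3ccccc3)(c3ccccc3)C(C)(C)C)(C#C)O2 | intermediate (not isolated)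
26 | (5R,7R,8R,9S,10S,13S)-16-[tert-butyl(diphenyl)silyl]oxy-7-hydroxy-6-oxo-9,13-epoxylabd-14-yn-8-yl acetate | CC(=O)O[C@]1(C)[C@@H](O)C(=O)[C@@H]2C(C)(C)CCC[C@]2(C)[C@@]12CC[C@@](CO[Si](c3ccccc3)(c3ccccc3)C(C)(C)C)(C#C)O2 | intermediate
27 | (5R,7R,8R,9S,10S,13S)-7,16-dihydroxy-6-oxo-9,13-epoxylabd-14-yn-8-yl acetate | CC(=O)O[C@]1(C)[C@@H](O)C(=O)[C@@H]2C(C)(C)CCC[C@]2(C)[C@@]12CC[C@@](CO)(C#C)O2 | intermediate
28 | (5R,7R,8R,9S,10S,13S)-7-hydroxy-6-oxo-9,13:15,16-diepoxylabd-14-en-8-yl acetate (CNP0275274.1) | CC(=O)O[C@]1(C)[C@@H](O)C(=O)[C@@H]2C(C)(C)CCC[C@]2(C)[C@@]12CC[C@@]1(C=COC1)O2 | target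

## Step count and least certain steps

Total: 21 steps. Longest linear sequence: 21 steps, from 1 to 28; 7 and 13 enter in steps 5 and 9.

**Step 6 (key step).** The quaternary C10 may migrate in competition with the methylene C7. Part of the reaction may also pass through a chelated arrangement, which would erode control at C8. Poor facial selectivity in step 5 would change which medium is needed: the C9 epimer of 9 would require the chelating Lewis acid instead of base. Fallback: starting from 6, a one-carbon ring enlargement with diazoethane under Sc(OTf)3 catalysis, in which the less substituted α-carbon should migrate, would give (2S,8aS)-2,5,5,8a-tetramethyl-3,5,6,7,8,8a-hexahydronaphthalen-1(2H)-one F1 (either C2 epimer serves). Deprotonation at its only enolisable position with KN(SiMe3)2 and oxidation of the enolate with 2-(phenylsulfonyl)-3-phenyloxaziridine, expected anti to the C10 methyl, comes back to the route at 10.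

**Step 9.** SN2 opening at the neopentyl-like oxirane carbon may be slow, and the strongly basic, aggregated dianion may be consumed by the free hydroxyl. Fallback: starting from 12, opening with MgI2 at the CH2 carbon would give the iodohydrin (1S,2R,8aS)-1-(iodomethyl)-2,5,5,8a-tetramethyl-1,2,3,5,6,7,8,8a-octahydronaphthalene-1,2-diol F2. Radical allylation of F2 with ethyl 2-[(tributylstannyl)methyl]acrylate (AIBN, benzene, 80 °C), which is little affected by crowding, would give ethyl 4-[(1S,2R,8aS)-1,2-dihydroxy-2,5,5,8a-tetramethyl-1,2,3,5,6,7,8,8a-octahydronaphthalen-1-yl]-2-methylidenebutanoate F3. Reduction of the ester with i-Bu2AlH comes back at 14.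

**Step 17.** The C4 or C10 methyl groups may shift to the C5 cation, ring B may contract by migration of C7, or the Lewis acid may ionise the tertiary acetate. Insufficient facial control in step 15 would also show up here as the trans-fused ketone.

**Step 19.** Facial selectivity at C7 may be poor: attack syn to the acetate, avoiding the axial C11 methylene, would give the C7 epimer. The allylic acetate of 23 may also ionise. Fallback: starting from 23, bromination with N-bromosuccinimide, expected on the same face as the oxidant, would give the 7α-bromo ketone (5R,7S,8S,9S,10S,13S)-7-bromo-16-[tert-butyl(diphenyl)silyl]oxy-6-oxo-9,13-epoxylabd-14-yn-8-yl acetate F4. SN2 displacement with HCO2Cs, with inversion and without participation by the cis acetate, would give the 7β-formate (5R,7R,8R,9S,10S,13S)-16-[tert-butyl(diphenyl)silyl]oxy-7-formyloxy-6-oxo-9,13-epoxylabd-14-yn-8-yl acetate F5. Methanolysis with KHCO3 in MeOH comes back at 26.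

**Step 7.** Methylenation of a carbonyl between two fully substituted carbons may be incomplete, and the aluminium centre may induce a further acyloin shift in 10. Fallback: starting from 10, a Peterson olefination in two stages: addition of Me3SiCH2Li/CeCl3 would give (1R,2R,8aS)-2,5,5,8a-tetramethyl-1-[(trimethylsilyl)methyl]-1,2,3,5,6,7,8,8a-octahydronaphthalene-1,2-diol F6, and syn elimination with KH comes back at 11.

## Further compounds

F1 | step 6 | (2S,8aS)-2,5,5,8a-tetramethyl-3,5,6,7,8,8a-hexahydronaphthalen-1(2H)-one | C[C@H]1CC=C2C(C)(C)CCC[C@]2(C)C1=O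
F2 | step 9 | (1S,2R,8aS)-1-(iodomethyl)-2,5,5,8a-tetramethyl-1,2,3,5,6,7,8,8a-octahydronaphthalene-1,2-diol | O[C@]1(C)CC=C2C(C)(C)CCC[C@]2(C)[C@@]1(O)CI
F3 | step 9 | ethyl 4-[(1S,2R,8aS)-1,2-dihydroxy-2,5,5,8a-tetramethyl-1,2,3,5,6,7,8,8a-octahydronaphthalen-1-yl]-2-methylidenebutanoate | O[C@]1(C)CC=C2C(C)(C)CCC[C@]2(C)[C@@]1(O)CCC(=C)C(=O)OCC
F4 | step 19 | (5R,7S,8S,9S,10S,13S)-7-bromo-16-[tert-butyl(diphenyl)silyl]oxy-6-oxo-9,13-epoxylabd-14-yn-8-yl acetate | CC(=O)O[C@]1(C)[C@H](Br)C(=O)[C@@H]2C(C)(C)CCC[C@]2(C)[C@@]12CC[C@@](CO[Si](c3ccccc3)(c3ccccc3)C(C)(C)C)(C#C)O2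
F5 | step 19 | (5R,7R,8R,9S,10S,13S)-16-[tert-butyl(diphenyl)silyl]oxy-7-formyloxy-6-oxo-9,13-epoxylabd-14-yn-8-yl acetate | CC(=O)O[C@]1(C)[C@@H](OC=O)C(=O)[C@@H]2C(C)(C)CCC[C@]2(C)[C@@]12CC[C@@](CO[Si](c3ccccc3)(c3ccccc3)C(C)(C)C)(C#C)O2
F6 | step 7 | (1R,2R,8aS)-2,5,5,8a-tetramethyl-1-[(trimethylsilyl)methyl]-1,2,3,5,6,7,8,8a-octahydronaphthalene-1,2-diol | O[C@]1(C)CC=C2C(C)(C)CCC[C@]2(C)[C@]1(O)C[Si](C)(C)C
A1 | alternative 1 | (1R,2S)-2-{[tert-butyl(dimethyl)silyl]oxymethyl}-2,6,6-trimethylcyclohex-3-ene-1-carboxylic acid | OC(=O)[C@@H]1C(C)(C)CC=C[C@]1(C)CO[Si](C)(C)C(C)(C)C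
A2 | alternative 2 | (8R,9S,10S,13S)-8-(methoxymethoxy)-9,13-epoxylabd-5-en-15,16-olide | COCO[C@]1(C)CC=C2C(C)(C)CCC[C@]2(C)[C@@]13CC[C@@]4(CC(=O)OC4)O3
A3 | alternative 3 | 2,6-dimethyl-1,4-benzoquinone | CC1=CC(=O)C=C(C)C1=O
A4 | alternative 3 | 4-methylpenta-1,3-diene | CC(C)=CC=C
A5 | alternative 3 | (4aR,8aS)-2,5,5,8a-tetramethyl-4a,5,8,8a-tetrahydronaphthalene-1,4-dione | CC1=CC(=O)[C@@H]2C(C)(C)C=CC[C@]2(C)C1=O
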